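**Retrosynthetic overview**

- The target is reached by one acid-mediated cleavage of two MOM ethers and a dioxolane on ring B; the last skeletal disconnection before that is a (4+2) cycloaddition/aromatization that builds ring A.
- The feature the strategy rests on: ring A is a pentasubstituted methyl resorcylate. Its adjacent C1 (CO2Me) and C2 (CH2O-acyl) are the two alkyne carbons of a 2-ynoate, and its C3–C6 run (H, OH, CH3, OH) is the four-carbon bis(silyloxy)diene derived from methyl 2-methylacetoacetate.
- The ynoate comes from SN2 esterification of the ring B cesium carboxylate with methyl 4-chlorobut-2-ynoate (made from propargyl chloride), so the hindered acid is never acylated and a free ortho-hydroxymethyl benzoate never exists.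
- The ring B acid comes from orcinol by bis-MOM protection, ortho-metalation/formylation, dioxolane formation and a second ortho-metalation/carboxylation.
- Ring order: ring B is bought (orcinol); ring A is the only ring constructed, in the key step, after the ester link is in place.

Key step: step 9

Assumption: the silyl enol ether, its dienolate and the diene are drawn as single geometric isomers. A mixture is expected and is without consequence, because both sp2 carbons concerned end up in aromatic ring A; the racemic stereocenter of the keto ester is lost on enolization.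

**Route**

Step 1
Reactants: 1 orcinol (5-methylbenzene-1,3-diol)
Product: 2 1,3-bis(methoxymethoxy)-5-methylbenzene
Conditions: MOMCl, i-Pr2NEt, CH2Cl2, 0 °C → rt
Reagents that add atoms: chloromethyl methyl ether (MOMCl), COCCl
Why: Base-mediated O-alkylation of both phenols (Williamson-type etherification) should give the bis-MOM ether, whose acetal oxygens later direct both metalations.

Step 2
Reactants: 2 1,3-bis(methoxymethoxy)-5-methylbenzene
Product: 4 2,6-bis(methoxymethoxy)-4-methylbenzaldehyde, via 2-lithio aryl ether 3 (not isolated)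
Conditions: n-BuLi, TMEDA, THF, 0 °C; then DMF, 0 °C → rt; then H2O
Reagents that add atoms: N,N-dimethylformamide, CN(C)C=O
Why: Directed ortho-metalation should occur at the position flanked and chelated by both OMOM groups, and the aryllithium is formylated by DMF (Bouveault-type formylation).

Step 3
Reactants: 4 2,6-bis(methoxymethoxy)-4-methylbenzaldehyde
Product: 5 2-[2,6-bis(methoxymethoxy)-4-methylphenyl]-1,3-dioxolane
Conditions: TMSOCH2CH2OTMS, TMSOTf (cat.), CH2Cl2, −78 → −20 °C; then pyridine
Reagents that add atoms: 1,2-bis(trimethylsilyloxy)ethane, C[Si](C)(C)OCCO[Si](C)(C)C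
Why: Noyori acetalization is aprotic and cold, so it should form the dioxolane, driven by hexamethyldisiloxane formation, without the protic acid and heat that would endanger the aryl MOM ethers.

Step 4
Reactants: 5 2-[2,6-bis(methoxymethoxy)-4-methylphenyl]-1,3-dioxolane
Product: 8 3-(1,3-dioxolan-2-yl)-2,4-bis(methoxymethoxy)-6-methylbenzoic acid, via aryllithium 6 (not isolated), via lithium carboxylate 7 (not isolated)
Conditions: s-BuLi, TMEDA, THF, −78 °C; then CO2 (g), −78 → 0 °C; then cold dilute aq. HCl to pH 4, immediate extraction
Reagents that add atoms: carbon dioxide, O=C=O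
Why: A second directed ortho-metalation can only take place at the two symmetry-equivalent ring positions ortho to an OMOM group, and carboxylation of the aryllithium with CO2 should give the acid after a brief, cold, mildly acidic work-up that the acetals tolerate.

Step 5
Reactants: 9 propargyl chloride (3-chloroprop-1-yne)
Product: 11 methyl 4-chlorobut-2-ynoate, via lithium acetylide 10 (not isolated)
Conditions: MeLi, Et2O, −60 °C; then ClCO2Me, −60 °C → rt
Reagents that add atoms: methyl chloroformate, COC(=O)Cl
Why: Deprotonation of the terminal alkyne at low temperature is faster than substitution at the propargylic chloride, and C-acylation of the acetylide with the chloroformate gives the ynoate (acetylide alkoxycarbonylation).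

Step 6
Reactants: 8 3-(1,3-dioxolan-2-yl)-2,4-bis(methoxymethoxy)-6-methylbenzoic acid; 11 methyl 4-chlorobut-2-ynoate
Product: 13 methyl 4-{[3-(1,3-dioxolan-2-yl)-2,4-bis(methoxymethoxy)-6-methylbenzoyl]oxy}but-2-ynoate, via cesium carboxylate 12 (not isolated)
Conditions: Cs2CO3 (0.5 equiv), DMF, rt; then 11, 0 °C → rt
Reagents that add atoms: none
Why: SN2 O-alkylation of the cesium carboxylate at the ynoate-activated propargylic chloride esterifies the di-ortho-substituted acid without any attack at its hindered carbonyl, and the weakly basic carboxylate should neither isomerize the ynoate nor add to it competitively.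

Step 7
Reactants: 14 methyl 2-methyl-3-oxobutanoate (racemic)
Product: 15 methyl (2Z)-2-methyl-3-(trimethylsilyloxy)but-2-enoate
Conditions: TMSCl, Et3N, hexane, rt
Reagents that add atoms: chlorotrimethylsilane, C[Si](C)(C)Cl
Why: The readily enolized β-keto ester is O-silylated by TMSCl with amine base to give the β-silyloxy enoate (silyl enol ether formation).

Step 8
Reactants: 15 methyl (2Z)-2-methyl-3-(trimethylsilyloxy)but-2-enoate
Product: 17 (1Z)-1-methoxy-2-methyl-1,3-bis(trimethylsilyloxy)buta-1,3-diene, via lithium dienolate 16 (not isolated)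
Conditions: LiN(i-Pr)2, THF, −78 °C; then TMSCl, −78 °C → rt
Reagents that add atoms: chlorotrimethylsilane, C[Si](C)(C)Cl
Why: Kinetic γ-deprotonation of the β-silyloxy enoate gives the extended enolate, which is silylated on the ester oxygen to the 1,3-bis(silyloxy)diene (the standard preparation of Chan-type dienes).

Step 9
Reactants: 13 methyl 4-{[3-(1,3-dioxolan-2-yl)-2,4-bis(methoxymethoxy)-6-methylbenzoyl]oxy}but-2-ynoate; 17 (1Z)-1-methoxy-2-methyl-1,3-bis(trimethylsilyloxy)buta-1,3-diene
Product: 20 methyl 6-({[3-(1,3-dioxolan-2-yl)-2,4-bis(methoxymethoxy)-6-methylbenzoyl]oxy}methyl)-2,4-dihydroxy-3-methylbenzoate, via cyclohexadiene cycloadduct 18 (not isolated), via bis(trimethylsilyl) aryl ether 19 (not isolated)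
Conditions: 17 (3 equiv), toluene, 100 °C, sealed tube; then K2CO3 (cat.), MeOH, 0 °C
Reagents that add atoms: none
Why: The diene is a vinylogous silyl ketene acetal whose unsubstituted CH2 terminus carries the largest HOMO coefficient; it bonds to the ester-polarized β-carbon of ynoate 13 while the ketene acetal carbon bonds to the α-carbon, in an asynchronous normal-demand Diels–Alder reaction (in the stepwise limit, a Mukaiyama–Michael addition followed by 6-exo-trig closure of the allenoate carbon onto the dioxocarbenium carbon). The closest known reaction type is the cycloaddition of 1-alkoxy-1,3-bis(trimethylsilyloxy)buta-1,3-dienes with alkynoates to give salicylates and resorcylates, applied here to a 2-methyl diene and a 4-acyloxy ynoate. Ring A is closed in this intermolecular (4+2) mode, which forms the C2–C3 and C1–C6 bonds in one operation, and cyclohexa-1,4-diene ketal 18 aromatizes by 1,4-loss of methanol, so the only stereocenter formed (the ketal carbon of 18) is transient and needs no control. The selectivity required is regiochemical and is secured by the ynoate ester, which places H at C3 beside the acyloxymethyl carbon and the C6 oxygen beside the ester. Chemoselectivity follows from the masking of ring B, which offers the diene neither an aldehyde nor an acidic proton, and from the already acylated benzylic oxygen, which cannot lactonize onto the ester. Carbonate-catalysed methanolysis then cleaves only the two aryl silyl ethers and leaves the MOM ethers, the dioxolane and both esters untouched.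

Step 10
Reactants: 20 methyl 6-({[3-(1,3-dioxolan-2-yl)-2,4-bis(methoxymethoxy)-6-methylbenzoyl]oxy}methyl)-2,4-dihydroxy-3-methylbenzoate
Product: 21 methyl 6-{[(3-formyl-2,4-dihydroxy-6-methylbenzoyl)oxy]methyl}-2,4-dihydroxy-3-methylbenzoate (target)
Conditions: aq. HCl, MeOH–THF, 40 °C
Reagents that add atoms: water, O
Why: Acid-catalysed acetal cleavage (transfer of the MOM groups to methanol as dimethoxymethane and hydrolysis of the dioxolane) should free both phenols and the aldehyde, while the di-ortho-substituted benzyl ester and the methyl ester resist solvolysis and the ring A hydroxyls, both meta to the benzylic carbon, do not assist its ionization.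

**Compound list**

1 | orcinol (5-methylbenzene-1,3-diol) | Cc1cc(O)cc(O)c1 | starting material
2 | 1,3-bis(methoxymethoxy)-5-methylbenzene | COCOc1cc(C)cc(OCOC)c1 | intermediate
3 | [2,6-bis(methoxymethoxy)-4-methylphenyl]lithium | [Li]c1c(OCOC)cc(C)cc1OCOC | intermediate
4 | 2,6-bis(methoxymethoxy)-4-methylbenzaldehyde | COCOc1cc(C)cc(OCOC)c1C=O | intermediate
5 | 2-[2,6-bis(methoxymethoxy)-4-methylphenyl]-1,3-dioxolane | COCOc1cc(C)cc(OCOC)c1C1OCCO1 | intermediate
6 | [3-(1,3-dioxolan-2-yl)-2,4-bis(methoxymethoxy)-6-methylphenyl]lithium | [Li]c1c(C)cc(OCOC)c(C2OCCO2)c1OCOC | intermediate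
7 | lithium 3-(1,3-dioxolan-2-yl)-2,4-bis(methoxymethoxy)-6-methylbenzoate | [Li+].[O-]C(=O)c1c(C)cc(OCOC)c(C2OCCO2)c1OCOC | intermediate
8 | 3-(1,3-dioxolan-2-yl)-2,4-bis(methoxymethoxy)-6-methylbenzoic acid | OC(=O)c1c(C)cc(OCOC)c(C2OCCO2)c1OCOC | intermediate
9 | propargyl chloride (3-chloroprop-1-yne) | C#CCCl | starting material
10 | (3-chloroprop-1-yn-1-yl)lithium | [Li]C#CCCl | intermediate
11 | methyl 4-chlorobut-2-ynoate | COC(=O)C#CCCl | intermediate
12 | cesium 3-(1,3-dioxolan-2-yl)-2,4-bis(methoxymethoxy)-6-methylbenzoate | [Cs+].[O-]C(=O)c1c(C)cc(OCOC)c(C2OCCO2)c1OCOC | intermediate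
13 | methyl 4-{[3-(1,3-dioxolan-2-yl)-2,4-bis(methoxymethoxy)-6-methylbenzoyl]oxy}but-2-ynoate | COC(=O)C#CCOC(=O)c1c(C)cc(OCOC)c(C2OCCO2)c1OCOC | intermediate
14 | methyl 2-methyl-3-oxobutanoate (racemic) | COC(=O)C(C)C(C)=O | starting material
15 | methyl (2Z)-2-methyl-3-(trimethylsilyloxy)but-2-enoate | COC(=O)/C(C)=C(/C)O[Si](C)(C)C | intermediate
16 | lithium 1-methoxy-2-methyl-3-(trimethylsilyloxy)buta-1,3-dien-1-olate | C=C(O[Si](C)(C)C)/C(C)=C(/OC)O[Li] | intermediate
17 | (1Z)-1-methoxy-2-methyl-1,3-bis(trimethylsilyloxy)buta-1,3-diene | C=C(O[Si](C)(C)C)/C(C)=C(/OC)O[Si](C)(C)C | intermediate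
18 | methyl 2-({[3-(1,3-dioxolan-2-yl)-2,4-bis(methoxymethoxy)-6-methylbenzoyl]oxy}methyl)-6-methoxy-5-methyl-4,6-bis(trimethylsilyloxy)cyclohexa-1,4-diene-1-carboxylate (racemic at C6) | COC(=O)C1=C(COC(=O)c2c(C)cc(OCOC)c(C3OCCO3)c2OCOC)CC(O[Si](C)(C)C)=C(C)C1(OC)O[Si](C)(C)C | intermediate
19 | methyl 6-({[3-(1,3-dioxolan-2-yl)-2,4-bis(methoxymethoxy)-6-methylbenzoyl]oxy}methyl)-3-methyl-2,4-bis(trimethylsilyloxy)benzoate | COC(=O)c1c(COC(=O)c2c(C)cc(OCOC)c(C3OCCO3)c2OCOC)cc(O[Si](C)(C)C)c(C)c1O[Si](C)(C)C | intermediate
20 | methyl 6-({[3-(1,3-dioxolan-2-yl)-2,4-bis(methoxymethoxy)-6-methylbenzoyl]oxy}methyl)-2,4-dihydroxy-3-methylbenzoate | COC(=O)c1c(COC(=O)c2c(C)cc(OCOC)c(C3OCCO3)c2OCOC)cc(O)c(C)c1O | intermediate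
21 | methyl 6-{[(3-formyl-2,4-dihydroxy-6-methylbenzoyl)oxy]methyl}-2,4-dihydroxy-3-methylbenzoate | COC(=O)c1c(COC(=O)c2c(C)cc(O)c(C=O)c2O)cc(O)c(C)c1O | target

**Step count**

Total: 10 steps. Longest linear sequence: 7 steps (steps 1, 2, 3, 4, 6, 9, 10).

**Steps most likely to fail, with fallbacks**

1. Step 9. The β-carbon of ynoate 13 is substituted and carries a bulky aroyloxymethyl group, so cycloaddition may be slower than thermal decay of the diene (silyl migration, protodesilylation), leaving the ynoate unconverted. The fallback moves the cycloaddition to a small dienophile and forms the ester bond after ring A exists. It sets out from chloro ynoate 11 and diene 17. Their cycloaddition (toluene, 80 °C; then dilute aq. HCl, THF, which this acetal-free product tolerates) should pass through the cyclohexadiene cycloadduct F1 and the bis(trimethylsilyl) aryl ether F2 to give methyl 6-(chloromethyl)-2,4-dihydroxy-3-methylbenzoate F3. The benzylic chloride of F3 is then displaced by cesium carboxylate 12 (made from acid 8 with 0.5 equiv Cs2CO3; DMF, rt), under which the less acidic phenols stay protonated. The fallback returns to the route at compound 20.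

2. Step 4. Metalation at the ring position flanked by the methyl group may be incomplete, or deprotonation at the dioxolane C–H may compete and fragment the acetal. The fallback replaces deprotonation by halogen–metal exchange. It sets out from dioxolane 5: electrophilic bromination (NBS, NaHCO3, MeCN, 0 °C) at one of the two equivalent positions, each ortho and para to an OMOM group, should give 2-[3-bromo-2,6-bis(methoxymethoxy)-4-methylphenyl]-1,3-dioxolane F4. Bromine–lithium exchange (n-BuLi, THF, −78 °C) then delivers aryllithium 6, and CO2 followed by the same cold work-up gives lithium carboxylate 7 and returns to the route at acid 8.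

3. Step 6. The chloro ynoate may be lost to base-induced isomerization and oligomerization, or to conjugate addition of the carboxylate, before substitution at the propargylic carbon is complete. The fallback attaches the three-carbon alkyne first and adds the ester carbon afterwards. It sets out from acid 8 as its cesium salt 12: alkylation with propargyl bromide (DMF, rt) should give prop-2-yn-1-yl 3-(1,3-dioxolan-2-yl)-2,4-bis(methoxymethoxy)-6-methylbenzoate F5. Carboxylation of the terminal alkyne (AgI (cat.), Cs2CO3, CO2 (1 atm), DMF, 50 °C) gives cesium 4-{[3-(1,3-dioxolan-2-yl)-2,4-bis(methoxymethoxy)-6-methylbenzoyl]oxy}but-2-ynoate F6, which is methylated in the same flask with MeI. The fallback returns to the route at ynoate 13.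

**Further compounds**

F1 | step 9 | methyl 2-(chloromethyl)-6-methoxy-5-methyl-4,6-bis(trimethylsilyloxy)cyclohexa-1,4-diene-1-carboxylate (racemic) | COC(=O)C1=C(CCl)CC(O[Si](C)(C)C)=C(C)C1(OC)O[Si](C)(C)C
F2 | step 9 | methyl 6-(chloromethyl)-3-methyl-2,4-bis(trimethylsilyloxy)benzoate | COC(=O)c1c(CCl)cc(O[Si](C)(C)C)c(C)c1O[Si](C)(C)C
F3 | step 9 | methyl 6-(chloromethyl)-2,4-dihydroxy-3-methylbenzoate | COC(=O)c1c(CCl)cc(O)c(C)c1O
F4 | step 4 | 2-[3-bromo-2,6-bis(methoxymethoxy)-4-methylphenyl]-1,3-dioxolane | COCOc1cc(C)c(Br)c(OCOC)c1C1OCCO1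
F5 | step 6 | prop-2-yn-1-yl 3-(1,3-dioxolan-2-yl)-2,4-bis(methoxymethoxy)-6-methylbenzoate | C#CCOC(=O)c1c(C)cc(OCOC)c(C2OCCO2)c1OCOC
F6 | step 6 | cesium 4-{[3-(1,3-dioxolan-2-yl)-2,4-bis(methoxymethoxy)-6-methylbenzoyl]oxy}but-2-ynoate | [Cs+].[O-]C(=O)C#CCOC(=O)c1c(C)cc(OCOC)c(C2OCCO2)c1OCOC
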